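The runs come from a simulation with constants of no real substance, and the scatter is random.

At 4.00 h in Tuesday's stirred two-phase flask, target stood at 23 % of the 0.50 M substrate charged, so target had appeared at 0.0288 M/h.

all flasks: substrate 0.50 M
- Tuesday's: reagent in the second phase 0.40 M; the very flask that is asked about, followed so far
- Saturday's: reagent in the second phase 0.20 M; run made earlier
- flask: reagent in the second phase 0.400 M; time 12 h; volume of the second phase over the first 2.0

| run | time / h | target / % | substrate / % |
|---|---|---|---|
| Tuesday's | 0.667 | 2 | 96 |
| Tuesday's | 1.33 | 9 | 93 |
| Tuesday's | 2.00 | 8 | 88 |
| Tuesday's | 3.00 | 14 | 85 |
| Tuesday's | 4.00 | 23 | 75 |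
| Saturday's | 0.667 | 5 | 98 |
| Saturday's | 1.33 | 3 | 97 |
| Saturday's | 2.50 | 8 | 93 |
| Saturday's | 4.00 | 11 | 92 |
| Saturday's | 8.00 | 16 | 80 |

(standard deviation of a reading: 2 percentage points)
- in the second phase: reagent in the second phase; everything else is in the first
- charges count per volume of the first phase; a concentration in a rate is the amount of a species over the volume of its own phase; every rate counts per litre of the first phase
- what was read earlier has a scatter of 2 percentage points, one standard deviation
- the earlier runs hold the two phases in the same ratio of volumes as the flask asked about
- target at 12 h, in percent of the substrate charged
- the change that raises the amount of target at 12 h, in percent of the substrate charged most ("none" if none brings more than 2 percentage points) (delta / zeta / none)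
- amount of target at 12 h, in percent of the substrate charged, after zeta
- delta: doubling the amount of reagent in the second phase, all else as stated
- zeta: doubling the transfer coefficient of the reagent in the second phase, all else as stated

I treated the reagent in the second phase as a store emptying by pseudo-first-order decay, each reagent giving one target. For Tuesday's flask, the draining time τ, the reagent charge over the early rate of target, was 13.9 h. Saturday's flask, with half the reagent, gave 14.5 h from its reading at 4.00 h, so τ did not follow the charge, within a scatter of 2 percentage points. Target at time t is then the charge times one minus e to the power −t/τ, which gave me 46.2 % at 12 h. Delta kept τ and gave me 92.4 %. Zeta, if τ is a transfer time, halved τ and gave me 65.7 %, so I expected delta to bring more.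

The forecast gave 44 %, delta and 52 % after zeta, noting that “The data cannot separate these”.

The flask gave 41.5 %, delta best at 15 points against 7.3 points for zeta, and 48.8 % after zeta.

    reagent in the reaction phase ⇌ reagent in the second phase, rate k1*([reagent in the reaction phase] - [reagent in the second phase]/K1) per volume of the first phase (partition coefficient = 0.587, kL = 0.127 /h)
    substrate + reagent in the reaction phase → target (k = 4.31 /M/h)
    reagent in the reaction phase + target → over-reacted product (k = 1.38 /M/h)
    substrate + target → side product (k = 0.0206 /M/h)

My figure for the flask stood 4.7 points above the result, and my zeta figure stood 17 points above its result. A neighbour flask charged 2.0 M of substrate with the same reagent, so I kept τ and the same molar amount of target, which is 11.6 % of that larger charge. At 12 h, this neighbour flask gave 10.6 % target with 83 % of its substrate left.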